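Ring A is unfunctionalised, and its C3–C4 edge joins the gem-dimethyl carbon C4 to the ring-fusion atoms C5 and C10: exactly the array hidden in the dimethylcyclobutane flank of (+)-verbenone, whose six-membered ring becomes ring B. Cuprate addition anti to the bridge sets C10; scission of the cyclobutane C4–C7 bond then unveils a C5 isopropenyl group trans to the C10 butenyl arm and frees a C8 ketone. Ring-closing metathesis of the two arms forms C3=C4 and closes ring A, the last ring, already trans-fused; hydromethylation completes C4. The C8 ketone gives the C7=C8 acid through its enol triflate, and a C9 butynyl chain becomes the E-allylic acetate by carboalumination.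

Key step: step 5

Remark: labdane numbering is used for every intermediate (ring A = C1–C5 and C10, ring B = C5–C10, C17 = carboxyl carbon), α/β refer to the usual drawing with the C10 methyl β, and (1R,5R)-(+)-verbenone is taken as a commercial compound.

Step 1
Reactants: 1 4-(trimethylsilyl)but-3-yn-1-ol
Product: 2 4-(trimethylsilyl)but-3-yn-1-yl trifluoromethanesulfonate
Conditions: Tf2O, 2,6-lutidine, CH2Cl2, −78 °C; used at once
Reagents that add atoms: trifluoromethanesulfonic anhydride, O=S(=O)(OS(=O)(=O)C(F)(F)F)C(F)(F)F
Why: Standard O-triflation of a primary alcohol; the triflate is chosen because the enolate of step 2 is too hindered for an unactivated homopropargylic iodide.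

Step 2
Reactants: 3 (1R,5R)-(+)-verbenone; 4 but-3-en-1-ylmagnesium bromide; 2 4-(trimethylsilyl)but-3-yn-1-yl trifluoromethanesulfonate
Product: 6 4-(but-3-en-1-yl)-4,6,6-trimethyl-3-[4-(trimethylsilyl)but-3-yn-1-yl]bicyclo[3.1.1]heptan-2-one (butenyl at C10 and alkynyl chain at C9 both anti to the C(CH3)2 bridge; 9α chain), via bromomagnesium enolate 5 (not isolated)
Conditions: 4, CuBr·SMe2 (10 mol %), THF, −40 °C; then 2, DMPU, −40 → 0 °C
Reagents that add atoms: none
Why: CuBr·SMe2-catalysed conjugate addition to the enone should occur on the face anti to the C(CH3)2 bridge, which sets C10 (butenyl α, methyl β), and the regiodefined enolate is C-alkylated by the primary triflate, again anti to the bridge (tandem conjugate addition–enolate alkylation).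

Step 3
Reactants: 6 the 9α-chain bicyclic ketone
Product: 8 C9 epimer of 6 (alkynyl chain syn to the C(CH3)2 bridge; 9β chain), via potassium enolate 7 (not isolated)
Conditions: KH, THF, 0 °C → rt; then AcOH, THF, −78 °C
Reagents that add atoms: none
Why: C9 is the only enolisable position (C7 is a bridgehead), so the enolate forms regiospecifically, and kinetic C-protonation from the open face anti to the bridge should place H anti and the chain syn, which is the 9β configuration of the target (enolisation–kinetic protonation).

Step 4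
Reactants: 8 the 9β-chain bicyclic ketone
Product: 11 3-(but-3-en-1-yl)-3-methyl-4-(prop-1-en-2-yl)-2-[4-(trimethylsilyl)but-3-yn-1-yl]cyclohexan-1-one (ring B ketone; C5 isopropenyl trans to C10 butenyl; C9 chain cis to the C10 methyl), via silyl enol ether iodide 9 (not isolated), via silyl enol ether diene 10 (not isolated)
Conditions: TMSCl, NaI, MeCN, 0 °C; then Et3N, 0 °C → rt; dilute aq. HCl work-up
Reagents that add atoms: none
Why: Iodotrimethylsilane activates the C8 ketone and the strained C4–C7 cyclobutane bond breaks heterolytically to the C7=C8 silyl enol ether and the tertiary C4 cation, which iodide captures (the known Lewis-acid ring opening of pinan-2-one-type ketones); mild loss of HI toward a methyl group gives the isopropenyl group and hydrolysis returns the C8 ketone, with C5, C9 and C10 untouched.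

Step 5
Reactants: 11 the monocyclic ring B ketone
Product: 12 5,8a-dimethyl-1-[4-(trimethylsilyl)but-3-yn-1-yl]-3,4,4a,7,8,8a-hexahydronaphthalen-2(1H)-one (trans-fused; 5α-H; 10β-CH3; 9β chain; C3=C4 olefin carrying one C4 methyl)
Conditions: second-generation Grubbs catalyst RuCl2(=CHPh)(PCy3)(H2IMes) (5 mol %), CH2Cl2 (0.01 M), 40 °C
Reagents that add atoms: none
Why: The Ru=CHPh alkylidene of RuCl2(=CHPh)(PCy3)(H2IMes) engages the monosubstituted butenyl olefin first, then the 1,1-disubstituted isopropenyl olefin intramolecularly through a ruthenacyclobutane, and cycloreversion releases ethene and the trisubstituted C3=C4 olefin (olefin ring-closing metathesis). The closest known reaction type is the RCM of an isopropenyl group with a terminal alkenyl chain on the neighbouring ring carbon to give a fused 1-methylcyclohexene. Ring A closes as a six-membered ring by joining the two chain termini C3 and C4, the bonds C5–C4 and C10–C1 being already in place. No stereocentre is formed: C5 comes from verbenone and C10 from the bridge-controlled cuprate addition, so the two arms are trans-diequatorial on ring B and the ring can only close trans-fused. The step needs chemoselectivity for the two terminal olefins over the alkyne (enyne metathesis) and for cyclisation over oligomerisation; the trimethylsilyl cap on the internal alkyne, the favourable ring size and dilution should secure this.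

Step 6
Reactants: 12 the trans-fused octalinone
Product: 14 5,5,8a-trimethyl-1-[4-(trimethylsilyl)but-3-yn-1-yl]octahydronaphthalen-2(1H)-one (trans-decalin; 5α-H; 10β-CH3; 9β chain; C8 ketone), via sulfonylhydrazide 13 (not isolated)
Conditions: Fe(acac)3 (30 mol %), PhSiH3, CH2=N–NHSO2CH3, THF/MeOH, rt; then Et3N, MeOH, 60 °C
Reagents that add atoms: formaldehyde methanesulfonylhydrazone, C=NNS(C)(=O)=O
Why: Hydrogen atom transfer to C3 from the Fe–H species generated from Fe(acac)3 and PhSiH3 gives the tertiary C4 radical, which adds to the C=N bond of the formaldehyde hydrazone; on warming the alkyl sulfonylhydrazide loses sulfinate and dinitrogen and leaves the second C4 methyl group (olefin hydromethylation; C4 becomes CMe2, so no stereocentre arises).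

Step 7
Reactants: 14 the trans-decalin C8 ketone
Product: 16 the C8 enol triflate with a C7=C8 double bond (5α-H; 10β-CH3; 9β chain), via lithium enolate 15 (not isolated)
Conditions: LDA, THF, −78 °C; then PhNTf2, −78 → 0 °C
Reagents that add atoms: N-phenylbis(trifluoromethanesulfonimide), O=S(=O)(N(c1ccccc1)S(=O)(=O)C(F)(F)F)C(F)(F)F
Why: LDA removes the unhindered C7 proton under kinetic control (C9–H is tertiary and flanked by quaternary C10), and the C7=C8 enolate is O-triflated, so C9 is no longer epimerisable (kinetic enol triflate formation).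

Step 8
Reactants: 16 the enol triflate
Product: 17 methyl ester of the C7=C8 unsaturated C17 acid carrying the 9β 4-(trimethylsilyl)but-3-ynyl chain
Conditions: Pd(OAc)2 (5 mol %), PPh3 (10 mol %), CO (1 atm), Et3N, MeOH/DMF, 60 °C
Reagents that add atoms: carbon monoxide, [C-]#[O+]; methanol, CO
Why: Pd(OAc)2/PPh3-catalysed methoxycarbonylation of the enol triflate (oxidative addition, CO insertion, methanolysis) attaches C17 to C8 with the double bond fixed at C7=C8.

Step 9
Reactants: 17 the silylalkynyl methyl ester
Product: 18 9β-(but-3-yn-1-yl) C7=C8 unsaturated C17 carboxylic acid (5α-H; 10β-CH3)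
Conditions: KOH, MeOH/H2O, 65 °C; then aq. HCl to pH 3
Reagents that add atoms: potassium hydroxide (hydroxide oxygen), [K+].[OH-]
Why: Saponification of the hindered conjugated ester and protodesilylation of the alkynylsilane both occur in hot methanolic hydroxide; the double bond should stay at the conjugated C7=C8 position because the carboxylate, once formed, resists γ-deprotonation at C9 or C6.

Step 10
Reactants: 18 the alkynyl acid
Product: 21 15-hydroxylabda-7,13E-dien-17-oic acid, via alkenylalane 19 (not isolated), via lithium alanate 20 (not isolated)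
Conditions: Me3Al (3 equiv), Cp2ZrCl2 (25 mol %), CH2Cl2, 0 °C → rt; then MeLi, THF, −78 °C; (CH2O)n, −78 °C → rt; aq. HCl
Reagents that add atoms: trimethylaluminium, C[Al](C)C; formaldehyde (as paraformaldehyde), C=O
Why: Cp2ZrCl2-catalysed carboalumination (Negishi) adds methyl and aluminium syn across the terminal alkyne with methyl on C13, and the alkenyl alanate reacts with formaldehyde with retention, so the C13=C14 olefin should be E; the acid is masked in the flask as its aluminium carboxylate.

Step 11
Reactants: 21 the hydroxy acid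
Product: 23 (5S,9R,10S)-15-acetoxylabda-7,13E-dien-17-oic acid, via mixed anhydride 22 (not isolated)
Conditions: Ac2O, pyridine, DMAP (cat.), CH2Cl2, 0 °C → rt; then THF/aq. NaHCO3, rt; acidify to pH 3
Reagents that add atoms: acetic anhydride, CC(=O)OC(C)=O
Why: Acetylation of the primary allylic alcohol; the mixed anhydride formed at the carboxyl group is hydrolysed by mild aqueous bicarbonate, which leaves the allylic acetate intact.

Compound list
1 | 4-(trimethylsilyl)but-3-yn-1-ol | C[Si](C)(C)C#CCCO | starting material
2 | 4-(trimethylsilyl)but-3-yn-1-yl trifluoromethanesulfonate | C[Si](C)(C)C#CCCOS(=O)(=O)C(F)(F)F | intermediate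
3 | (1R,5R)-(+)-verbenone, (1R,5R)-4,6,6-trimethylbicyclo[3.1.1]hept-3-en-2-one | CC1=CC(=O)[C@@H]2C[C@H]1C2(C)C | starting material
4 | but-3-en-1-ylmagnesium bromide | C=CCC[Mg]Br | starting material
5 | bromomagnesium enolate of the 4-butenyl adduct (butenyl anti to the bridge) | C1=C(O[Mg]Br)[C@@H]2C[C@@H](C2(C)C)[C@]1(C)CCC=C | intermediate
6 | 4-(but-3-en-1-yl)-4,6,6-trimethyl-3-[4-(trimethylsilyl)but-3-yn-1-yl]bicyclo[3.1.1]heptan-2-one, both chains anti to the C(CH3)2 bridge (9α chain) | C[Si](C)(C)C#CCC[C@@H]1C(=O)[C@@H]2C[C@@H](C2(C)C)[C@]1(C)CCC=C | intermediate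
7 | potassium enolate of 6 | C[Si](C)(C)C#CCCC1=C(O[K])[C@@H]2C[C@@H](C2(C)C)[C@]1(C)CCC=C | intermediate
8 | C9 epimer of 6, alkynyl chain syn to the C(CH3)2 bridge (9β chain) | C[Si](C)(C)C#CCC[C@H]1C(=O)[C@@H]2C[C@@H](C2(C)C)[C@]1(C)CCC=C | intermediate
9 | ring-opened C7=C8 trimethylsilyl enol ether with a 2-iodopropan-2-yl group on C5 | C[Si](C)(C)C#CCC[C@H]1C(O[Si](C)(C)C)=CC[C@@H](C(C)(C)I)[C@]1(C)CCC=C | intermediate
10 | ring-opened C7=C8 trimethylsilyl enol ether with an isopropenyl group on C5 | C[Si](C)(C)C#CCC[C@H]1C(O[Si](C)(C)C)=CC[C@@H](C(C)=C)[C@]1(C)CCC=C | intermediate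
11 | 3-(but-3-en-1-yl)-3-methyl-4-(prop-1-en-2-yl)-2-[4-(trimethylsilyl)but-3-yn-1-yl]cyclohexan-1-one, isopropenyl trans to butenyl, alkynyl chain cis to the methyl | C[Si](C)(C)C#CCC[C@H]1C(=O)CC[C@@H](C(C)=C)[C@]1(C)CCC=C | intermediate
12 | 5,8a-dimethyl-1-[4-(trimethylsilyl)but-3-yn-1-yl]-3,4,4a,7,8,8a-hexahydronaphthalen-2(1H)-one, trans-fused (5α-H, 10β-CH3, 9β chain) | C[Si](C)(C)C#CCC[C@H]1C(=O)CC[C@H]2C(C)=CCC[C@]12C | intermediate
13 | C4 adduct bearing CH3 and CH2NHNHSO2CH3 (mixture at C4) | C[Si](C)(C)C#CCC[C@H]1C(=O)CC[C@H]2C(C)(CNNS(C)(=O)=O)CCC[C@]12C | intermediate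
14 | 5,5,8a-trimethyl-1-[4-(trimethylsilyl)but-3-yn-1-yl]octahydronaphthalen-2(1H)-one, trans-decalin (5α-H, 10β-CH3, 9β chain) | C[Si](C)(C)C#CCC[C@H]1C(=O)CC[C@H]2C(C)(C)CCC[C@]12C | intermediate
15 | lithium C7=C8 enolate of 14 | C[Si](C)(C)C#CCC[C@H]1C(O[Li])=CC[C@H]2C(C)(C)CCC[C@]12C | intermediate
16 | C8 enol triflate of 14 (C7=C8) | C[Si](C)(C)C#CCC[C@H]1C(OS(=O)(=O)C(F)(F)F)=CC[C@H]2C(C)(C)CCC[C@]12C | intermediate
17 | methyl ester at C8 (C17), C7=C8 olefin, 9β 4-(trimethylsilyl)but-3-ynyl chain | C[Si](C)(C)C#CCC[C@H]1C(C(=O)OC)=CC[C@H]2C(C)(C)CCC[C@]12C | intermediate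
18 | 9β-(but-3-yn-1-yl) C7=C8 unsaturated C17 carboxylic acid | C#CCC[C@H]1C(C(=O)O)=CC[C@H]2C(C)(C)CCC[C@]12C | intermediate
19 | E-alkenyl dimethylalane (Al on C14, methyl on C13) with dimethylaluminium carboxylate | C[Al](C)/C=C(\C)CC[C@H]1C(C(=O)O[Al](C)C)=CC[C@H]2C(C)(C)CCC[C@]12C | intermediate
20 | lithium alkenyl trimethylalanate derived from 19 | [Li+].C[Al-](C)(C)/C=C(\C)CC[C@H]1C(C(=O)O[Al](C)C)=CC[C@H]2C(C)(C)CCC[C@]12C | intermediate
21 | 15-hydroxylabda-7,13E-dien-17-oic acid | OC/C=C(\C)CC[C@H]1C(C(=O)O)=CC[C@H]2C(C)(C)CCC[C@]12C | intermediate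
22 | 15-acetate of 21 with the carboxyl group as mixed acetic anhydride | CC(=O)OC/C=C(\C)CC[C@H]1C(C(=O)OC(C)=O)=CC[C@H]2C(C)(C)CCC[C@]12C | intermediate
23 | (5S,9R,10S)-15-acetoxylabda-7,13E-dien-17-oic acid | CC(=O)OC/C=C(\C)CC[C@H]1C(C(=O)O)=CC[C@H]2C(C)(C)CCC[C@]12C | target

Total step count: 11. Longest linear sequence: 11 steps (1 → 23, steps 1–11; the triflate 2 made in step 1 enters the main line in step 2).

Steps most likely to fail

Step 2. The hindered magnesium enolate, flanked by the new quaternary C10, may undergo O-alkylation or proton transfer and elimination of the triflate instead of C-alkylation, so that the chain is not attached at C9. The fallback sets out from 3 and 4: the conjugate addition is quenched with aqueous NH4Cl to give the butenyl ketone F1. Because only C9 can be enolised in this bicycle, its lithium enolate (LDA, THF, −78 °C) is added to 4-(trimethylsilyl)but-3-ynal F2, made from 1 by Parikh–Doering oxidation, to give the aldol F3. Mesylation and elimination (MsCl, Et3N, then DBU) give the alkylidene ketone F4. Conjugate reduction with [(Ph3P)CuH]6 and protonation of the resulting enolate from the face anti to the bridge should deliver 8 directly, where the route is rejoined; steps 2 and 3 are replaced.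

Step 4. The tertiary C4 cation may be trapped by the enol oxygen or the butenyl olefin, may lose a proton toward C5, or the acid formed may epimerise C9 before the ring opens. The fallback sets out from 8: acetolytic ring opening (BF3·OEt2, Zn(OAc)2, Ac2O, rt) gives the enol acetate tertiary acetate F5. MeLi (Et2O, −78 → 0 °C) cleaves both acetates without touching C9 and gives, after protonation, the hydroxy ketone F6. Dehydration of the tertiary alcohol (SOCl2, pyridine, 0 °C) toward the methyl group gives 11, where the route is rejoined.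

Step 6. The hindered tertiary C4 radical may be reduced (net hydrogenation of C3=C4) faster than it is trapped by the hydrazone, which would leave a single C4 methyl. The fallback sets out from 12 and is ionic: Markovnikov addition of dry HCl (CH2Cl2, −78 °C) gives the tertiary chloride F7, and ionisation with methyl transfer from Me3Al (CH2Cl2, −78 → −40 °C, cold enough to spare the ketone) gives 14, where the route is rejoined.

Further compounds
F1 | step 2 | 4-(but-3-en-1-yl)-4,6,6-trimethylbicyclo[3.1.1]heptan-2-one, butenyl anti to the bridge | C1C(=O)[C@@H]2C[C@@H](C2(C)C)[C@]1(C)CCC=C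
F2 | step 2 | 4-(trimethylsilyl)but-3-ynal | C[Si](C)(C)C#CCC=O
F3 | step 2 | aldol of F1 (C9) with F2, mixture at C9 and C11 | C[Si](C)(C)C#CCC(O)C1C(=O)[C@@H]2C[C@@H](C2(C)C)[C@]1(C)CCC=C
F4 | step 2 | C9=C11 alkylidene ketone from F3 | C[Si](C)(C)C#CCC=C1C(=O)[C@@H]2C[C@@H](C2(C)C)[C@]1(C)CCC=C
F5 | step 4 | ring-opened C7=C8 enol acetate with a 2-acetoxypropan-2-yl group on C5 | C[Si](C)(C)C#CCC[C@H]1C(OC(C)=O)=CC[C@@H](C(C)(C)OC(C)=O)[C@]1(C)CCC=C
F6 | step 4 | ring B ketone with a 2-hydroxypropan-2-yl group on C5 | C[Si](C)(C)C#CCC[C@H]1C(=O)CC[C@@H](C(C)(C)O)[C@]1(C)CCC=C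
F7 | step 6 | C4 tertiary chloride of the trans-decalin ketone (mixture at C4) | C[Si](C)(C)C#CCC[C@H]1C(=O)CC[C@H]2C(C)(Cl)CCC[C@]12C
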